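**Retrosynthetic overview**

1. The target is the homo-dimer ent-epifisetinidol-(4α→6)-ent-epifisetinidol. The interflavan bond C4(upper)–C6(lower) is cut first: C6 (para to O1, ortho to O7) attacks the C4 cation of a 4-alkoxyflavan anti to the 3-OH, so both halves are one benzyl-protected (2S,3S)-flavan-3-ol.
2. That flavan-3-ol comes from the (2S)-flavan-3-one by hydride delivery anti to the 2-aryl group (2,3-cis). Ring C of the ketone is made by one-carbon ring expansion of the five-membered ring of a (2S)-2-aryl-3-methylidene-2,3-dihydrobenzofuran: an oxidative 1,2-aryl shift with a trivalent iodine reagent turns the exocyclic CH2 into C4 and the old ring carbon into the C3 carbonyl.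
3. Enabling feature: in ring A, carbon C4a has O7 in the para position and O1 ortho. This makes C4a an electron-rich aryl terminus that migrates through a phenonium ion in preference to the O-substituted C2; the same O7/O1 pair later stabilises the C4 cation for the coupling.
4. The dihydrobenzofuran comes from a 5-exo Heck closure of a branched allyl aryl ether, whose stereocentre (future C2) is set by iridium-catalysed asymmetric allylic etherification of 5-(benzyloxy)-2-iodophenol with a 3,4-bis(benzyloxy)cinnamyl carbonate.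
5. Order of ring formation: rings A and B are bought as benzyl ethers; five-membered O-ring (Heck); ring C by expansion (key step); the second ring C is the same compound; union of the two flavan units; hydrogenolysis.

Key step: step 7

Assumption: the phosphoramidite antipode used in step 5 is the one that delivers the (R)-ether 8 (expected to be the (Ra,Rc,Rc) ligand by analogy with cinnamyl carbonates; otherwise its mirror image is used).

**Route**

Step 1
Reactants: 1 3,4-bis(benzyloxy)benzaldehyde
Product: 2 ethyl (E)-3-[3,4-bis(benzyloxy)phenyl]prop-2-enoate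
Conditions: triethyl phosphonoacetate, LiCl, DBU, MeCN, rt
Reagents that add atoms: triethyl phosphonoacetate, CCOC(=O)CP(=O)(OCC)OCC
Why: Horner–Wadsworth–Emmons olefination (Masamune–Roush conditions) of an aryl aldehyde with a stabilised phosphonate should give the (E)-enoate through reversible addition and collapse of the anti oxaphosphetane; no stereocentre is formed.

Step 2
Reactants: 2 ethyl (E)-3-[3,4-bis(benzyloxy)phenyl]prop-2-enoate
Product: 3 (E)-3-[3,4-bis(benzyloxy)phenyl]prop-2-en-1-ol
Conditions: i-Bu2AlH (2.2 equiv), CH2Cl2, −78 °C; aq. potassium sodium tartrate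
Reagents that add atoms: none
Why: 1,2-reduction of the conjugated ester by the aluminium hydride at low temperature should give the allylic alcohol with the (E)-alkene intact; no stereocentre is formed.

Step 3
Reactants: 3 (E)-3-[3,4-bis(benzyloxy)phenyl]prop-2-en-1-ol
Product: 4 (E)-3-[3,4-bis(benzyloxy)phenyl]prop-2-en-1-yl methyl carbonate
Conditions: ClCO2Me, pyridine, CH2Cl2, 0 °C
Reagents that add atoms: methyl chloroformate, COC(=O)Cl
Why: O-acylation of the primary allylic alcohol with a chloroformate gives the linear carbonate, the standard leaving group for iridium-catalysed allylation; no stereocentre is formed.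

Step 4
Reactants: 5 3-(benzyloxy)phenol
Product: 6 5-(benzyloxy)-2-iodophenol
Conditions: I2 (1.0 equiv), NaHCO3, THF/H2O, 0 °C
Reagents that add atoms: iodine, II
Why: electrophilic aromatic iodination of the phenoxide should take place at the carbon ortho to the phenoxide oxygen and para to the benzyloxy group (doubly activated, while the site between the two oxygens is shielded), the usual course for 3-alkoxyphenols under these conditions; no stereocentre is formed.

Step 5
Reactants: 6 5-(benzyloxy)-2-iodophenol and 4 (E)-3-[3,4-bis(benzyloxy)phenyl]prop-2-en-1-yl methyl carbonate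
Product: 8 4-(benzyloxy)-2-({(1R)-1-[3,4-bis(benzyloxy)phenyl]prop-2-en-1-yl}oxy)-1-iodobenzene, via lithium aryloxide 7 (not isolated)
Conditions: n-BuLi (1.0 equiv), THF, 0 °C; then 4, [Ir(cod)Cl]2 (2 mol %), O,O'-(1,1'-binaphthyl-2,2'-diyl)-N,N-bis(1-phenylethyl)phosphoramidite (4 mol %, antipode as assumed), THF, 50 °C; aqueous work-up
Reagents that add atoms: none
Why: iridium-catalysed asymmetric allylic etherification: the cyclometalated Ir–phosphoramidite complex ionises the carbonate to a π-allyl complex and the aryloxide attacks the aryl-bearing terminus (branched selectivity) on the face dictated by the ligand, which sets the stereocentre that becomes C2.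

Step 6
Reactants: 8 4-(benzyloxy)-2-({(1R)-1-[3,4-bis(benzyloxy)phenyl]prop-2-en-1-yl}oxy)-1-iodobenzene
Product: 9 (2S)-6-(benzyloxy)-2-[3,4-bis(benzyloxy)phenyl]-3-methylidene-2,3-dihydro-1-benzofuran
Conditions: Pd(OAc)2 (5 mol %), PPh3 (10 mol %), Ag2CO3 (1.2 equiv), MeCN, 70 °C
Reagents that add atoms: none
Why: intramolecular Mizoroki–Heck reaction: oxidative addition into the C–I bond, 5-exo-trig carbopalladation of the vinyl group and elimination of the only β-hydrogen (on C3) give the exocyclic alkene, while Ag2CO3 removes iodide and suppresses the Pd–H re-addition that would move the double bond into the ring; the stereocentre is not involved (R becomes S only through the CIP priorities).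

Step 7
Reactants: 9 (2S)-6-(benzyloxy)-2-[3,4-bis(benzyloxy)phenyl]-3-methylidene-2,3-dihydro-1-benzofuran
Product: 11 (2S)-7-(benzyloxy)-2-[3,4-bis(benzyloxy)phenyl]chroman-3-one, via flavan-3-one dimethyl ketal 10 (not isolated)
Conditions: PhI(OH)OTs (1.05 equiv), MeOH/H2O 95:5, 0 °C, 15 min; aq. NaHCO3
Reagents that add atoms: water, O
Why: Oxidative ring expansion by a trivalent iodine reagent (1,2-aryl shift): the electrophilic iodane adds to the terminal CH2 of the exocyclic alkene while methanol adds to C3, whose cation is stabilised by the para benzyloxy oxygen and by O1; the ring-A carbon C3a (future C4a) then attacks the CH2 carbon ipso as iodobenzene leaves, the C3–C3a bond breaks, and the 3-methoxy oxocarbenium ion is trapped as ketal 10, which is hydrolysed to 11. The closest known reaction is the PhI(OH)OTs-mediated conversion of 1-methylidene benzocycloalkanes into ring-enlarged β-benzocycloalkanones, itself a case of the oxidative aryl migration of 1,1-disubstituted styrenes. Ring C is not closed by a cyclisation: it arises from the five-membered ring by insertion of the exocyclic carbon between C3 and C3a through a spiro phenonium ion formed in 3-exo fashion. No stereocentre is created; C2 is a spectator whose bonds are not touched, and its configuration should hold as long as ketone 11 is not enolised, hence the ketal stage, 0 °C and the bicarbonate quench. The step needs the aryl carbon and not the O-bearing C2 to migrate, and the alkene not to isomerise to the benzofuran: the first is secured by the para-alkoxy aryl group (C2 is deactivated by O1 and would lead to the flavanone skeleton), the second by fast iodane addition at low temperature.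

Step 8
Reactants: 11 (2S)-7-(benzyloxy)-2-[3,4-bis(benzyloxy)phenyl]chroman-3-one
Product: 12 (2S,3S)-7-(benzyloxy)-2-[3,4-bis(benzyloxy)phenyl]chroman-3-ol (tri-O-benzyl-ent-epifisetinidol)
Conditions: LiBH(s-Bu)3, LiBr, THF, −78 °C; then H2O
Reagents that add atoms: none
Why: diastereoselective ketone reduction with a bulky trialkylborohydride: the hydride should approach C3 from the face opposite the pseudo-equatorial 2-aryl group, so the hydroxyl ends up cis to the aryl group (2S,3S), the known course for flavan-3-ones, and the low temperature keeps C2 from enolising.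

Step 9
Reactants: 12 (2S,3S)-7-(benzyloxy)-2-[3,4-bis(benzyloxy)phenyl]chroman-3-ol
Product: 13 (2S,3S,4R)-7-(benzyloxy)-2-[3,4-bis(benzyloxy)phenyl]-4-(2-ethoxyethoxy)chroman-3-ol
Conditions: DDQ (2 equiv), 2-ethoxyethanol (5 equiv), CH2Cl2, rt
Reagents that add atoms: 2-ethoxyethanol, CCOCCO
Why: DDQ-mediated benzylic oxidation: hydride abstraction at C4 gives a cation stabilised by O7 (para to C4a) and O1 (ortho), and 2-ethoxyethanol should add anti to the quasi-axial 3-OH to give the 3,4-trans ether; the configuration at C4 is provisional because this centre is ionised again in step 10, and simple benzyl ethers are not attacked.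

Step 10
Reactants: 13 (2S,3S,4R)-7-(benzyloxy)-2-[3,4-bis(benzyloxy)phenyl]-4-(2-ethoxyethoxy)chroman-3-ol and 12 (2S,3S)-7-(benzyloxy)-2-[3,4-bis(benzyloxy)phenyl]chroman-3-ol (4 equiv)
Product: 14 (2S,3S,4S)-7-(benzyloxy)-2-[3,4-bis(benzyloxy)phenyl]-4-{(2S,3S)-7-(benzyloxy)-2-[3,4-bis(benzyloxy)phenyl]-3-hydroxychroman-6-yl}chroman-3-ol
Conditions: Me3SiOTf (0.5 equiv), CH2Cl2, −78 to −20 °C; Et3N quench
Reagents that add atoms: none
Why: Lewis-acid-promoted Friedel–Crafts alkylation (flavan-4-yl cation plus arene, the standard proanthocyanidin coupling): Me3SiOTf ionises the C4 ether of 13, and C6 of 12 (para to O1, ortho to O7, less hindered than C8) should attack anti to the quasi-axial 3-OH and to the 2-aryl group, setting C4 as 3,4-trans (4α in this enantiomeric series), while the excess of 12 holds back self-condensation of 13.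

Step 11
Reactants: 14 (2S,3S,4S)-7-(benzyloxy)-2-[3,4-bis(benzyloxy)phenyl]-4-{(2S,3S)-7-(benzyloxy)-2-[3,4-bis(benzyloxy)phenyl]-3-hydroxychroman-6-yl}chroman-3-ol
Product: 15 (2S,3S,4R)-2-(3,4-dihydroxyphenyl)-4-[(2S,3S)-2-(3,4-dihydroxyphenyl)-3,7-dihydroxychroman-6-yl]chromane-3,7-diol (CNP0187520.4)
Conditions: H2 (1 atm), Pd(OH)2/C, THF/MeOH/H2O, rt
Reagents that add atoms: none
Why: catalytic hydrogenolysis of the six benzyl ethers over Pd(OH)2/C under neutral conditions, under which the interflavan bond and the benzylic C2–O1 bonds are known to survive; no stereocentre is touched (the C4 descriptor changes from S to R only because the CIP priorities change on debenzylation).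

**Compound list**

1 | 3,4-bis(benzyloxy)benzaldehyde | O=Cc1ccc(OCc2ccccc2)c(OCc2ccccc2)c1 | starting material
2 | ethyl (E)-3-[3,4-bis(benzyloxy)phenyl]prop-2-enoate | CCOC(=O)/C=C/c1ccc(OCc2ccccc2)c(OCc2ccccc2)c1 | intermediate
3 | (E)-3-[3,4-bis(benzyloxy)phenyl]prop-2-en-1-ol | OC/C=C/c1ccc(OCc2ccccc2)c(OCc2ccccc2)c1 | intermediate
4 | (E)-3-[3,4-bis(benzyloxy)phenyl]prop-2-en-1-yl methyl carbonate | COC(=O)OC/C=C/c1ccc(OCc2ccccc2)c(OCc2ccccc2)c1 | intermediate
5 | 3-(benzyloxy)phenol | Oc1cccc(OCc2ccccc2)c1 | starting material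
6 | 5-(benzyloxy)-2-iodophenol | Oc1cc(OCc2ccccc2)ccc1I | intermediate
7 | lithium 5-(benzyloxy)-2-iodophenoxide (not isolated) | [Li+].[O-]c1cc(OCc2ccccc2)ccc1I | intermediate
8 | 4-(benzyloxy)-2-({(1R)-1-[3,4-bis(benzyloxy)phenyl]prop-2-en-1-yl}oxy)-1-iodobenzene | c1ccccc1COc1ccc(I)c(c1)O[C@@H](c1ccc(OCc3ccccc3)c(OCc3ccccc3)c1)C=C | intermediate
9 | (2S)-6-(benzyloxy)-2-[3,4-bis(benzyloxy)phenyl]-3-methylidene-2,3-dihydro-1-benzofuran | c1ccccc1COc1ccc2c(c1)O[C@@H](c1ccc(OCc3ccccc3)c(OCc3ccccc3)c1)C2=C | intermediate
10 | (2S)-7-(benzyloxy)-2-[3,4-bis(benzyloxy)phenyl]-3,3-dimethoxychromane (not isolated) | c1ccccc1COc1ccc2c(c1)O[C@@H](c1ccc(OCc3ccccc3)c(OCc3ccccc3)c1)C(OC)(OC)C2 | intermediate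
11 | (2S)-7-(benzyloxy)-2-[3,4-bis(benzyloxy)phenyl]chroman-3-one | c1ccccc1COc1ccc2c(c1)O[C@@H](c1ccc(OCc3ccccc3)c(OCc3ccccc3)c1)C(=O)C2 | intermediate
12 | (2S,3S)-7-(benzyloxy)-2-[3,4-bis(benzyloxy)phenyl]chroman-3-ol | c1ccccc1COc1ccc2c(c1)O[C@@H](c1ccc(OCc3ccccc3)c(OCc3ccccc3)c1)[C@@H](O)C2 | intermediate
13 | (2S,3S,4R)-7-(benzyloxy)-2-[3,4-bis(benzyloxy)phenyl]-4-(2-ethoxyethoxy)chroman-3-ol | c1ccccc1COc1ccc2c(c1)O[C@@H](c1ccc(OCc3ccccc3)c(OCc3ccccc3)c1)[C@@H](O)[C@@H]2OCCOCC | intermediate
14 | (2S,3S,4S)-7-(benzyloxy)-2-[3,4-bis(benzyloxy)phenyl]-4-{(2S,3S)-7-(benzyloxy)-2-[3,4-bis(benzyloxy)phenyl]-3-hydroxychroman-6-yl}chroman-3-ol | c1ccccc1COc1ccc2c(c1)O[C@@H](c1ccc(OCc3ccccc3)c(OCc3ccccc3)c1)[C@@H](O)[C@@H]2c1cc2c(cc1OCc1ccccc1)O[C@@H](c1ccc(OCc3ccccc3)c(OCc3ccccc3)c1)[C@@H](O)C2 | intermediate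
15 | (2S,3S,4R)-2-(3,4-dihydroxyphenyl)-4-[(2S,3S)-2-(3,4-dihydroxyphenyl)-3,7-dihydroxychroman-6-yl]chromane-3,7-diol | Oc1ccc2c(c1)O[C@@H](c1ccc(O)c(O)c1)[C@@H](O)[C@@H]2c1cc2c(cc1O)O[C@@H](c1ccc(O)c(O)c1)[C@@H](O)C2 | target

**Step count and risks**

Total steps: 11. Longest linear sequence: 10 (steps 1, 2, 3, 5, 6, 7, 8, 9, 10, 11).

Step 7 (key ring expansion). What may go wrong: the C3 cation or the acid set free may move the exocyclic double bond into the ring (aromatisation to a benzofuran, which erases C2) before the aryl shift, or C2 may partly epimerise while ketal 10 is hydrolysed. The fallback is the same ring expansion done as a stepwise semipinacol shift, with no cation at C3 and no acid. Setting out from 9, dihydroxylation (OsO4 cat., NMO, acetone/H2O) on the face anti to the 2-aryl group should give the diol (2S,3S)-6-(benzyloxy)-2-[3,4-bis(benzyloxy)phenyl]-3-(hydroxymethyl)-2,3-dihydro-1-benzofuran-3-ol F1. Sulfonylation of the primary hydroxyl (MsCl, Et3N, CH2Cl2, −20 °C) should give [(2S,3S)-6-(benzyloxy)-2-[3,4-bis(benzyloxy)phenyl]-3-hydroxy-2,3-dihydro-1-benzofuran-3-yl]methyl methanesulfonate F2. Et3Al (CH2Cl2, −78 °C) should then drive the 1,2-shift of the same ring-A carbon from C3 to the CH2 carbon with loss of mesylate, and the route is rejoined at ketone 11.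

Step 9 (C4 oxidation). What may go wrong: hydride abstraction from C4 may be slow on a ring A that lacks O5, with competing oxidation at the C2–H of the dialkoxybenzylic ether or over-oxidation of 13. The fallback activates C4 through the ketone instead of abstracting hydride from the alcohol. Setting out from ketone 11 and alcohol 12 (excess), AgBF4 in THF (monovalent silver oxidises the C3/C4 enol, a known way to join flavan-3-ones to flavan-3-ols at C4) should give (2S,4S)-7-(benzyloxy)-2-[3,4-bis(benzyloxy)phenyl]-4-{(2S,3S)-7-(benzyloxy)-2-[3,4-bis(benzyloxy)phenyl]-3-hydroxychroman-6-yl}chroman-3-one F3, with the C4 aryl group expected trans to the 2-aryl group. Reduction with LiBH(s-Bu)3 (THF, −78 °C) should then give 14, where the route is rejoined; steps 9 and 10 are bypassed, and the facial course of this reduction would have to be confirmed.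

Step 10 (interflavan coupling). What may go wrong: ring A of 12 carries no O5 and may be too weak a nucleophile, so that self-condensation of 13 or attack through C8 takes over. The fallback uses a free-phenol nucleophile in place of the benzyl ether. Setting out from 12, hydrogenolysis (H2, Pd(OH)2/C) should give ent-epifisetinidol, (2S,3S)-2-(3,4-dihydroxyphenyl)chromane-3,7-diol F4, whose resorcinol ring with the free 7-OH is the stronger and more C6-selective nucleophile. With 13 and Me3SiOTf (THF/CH2Cl2, −40 °C) it should give the half-protected dimer (2S,3S,4R)-7-(benzyloxy)-2-[3,4-bis(benzyloxy)phenyl]-4-[(2S,3S)-2-(3,4-dihydroxyphenyl)-3,7-dihydroxychroman-6-yl]chroman-3-ol F5. Hydrogenolysis as in step 11 then gives 15, where the route is rejoined.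

**Further compounds**

F1 | step 7 | (2S,3S)-6-(benzyloxy)-2-[3,4-bis(benzyloxy)phenyl]-3-(hydroxymethyl)-2,3-dihydro-1-benzofuran-3-ol | c1ccccc1COc1ccc2c(c1)O[C@@H](c1ccc(OCc3ccccc3)c(OCc3ccccc3)c1)[C@@]2(O)CO
F2 | step 7 | [(2S,3S)-6-(benzyloxy)-2-[3,4-bis(benzyloxy)phenyl]-3-hydroxy-2,3-dihydro-1-benzofuran-3-yl]methyl methanesulfonate | c1ccccc1COc1ccc2c(c1)O[C@@H](c1ccc(OCc3ccccc3)c(OCc3ccccc3)c1)[C@@]2(O)COS(C)(=O)=O
F3 | step 9 | (2S,4S)-7-(benzyloxy)-2-[3,4-bis(benzyloxy)phenyl]-4-{(2S,3S)-7-(benzyloxy)-2-[3,4-bis(benzyloxy)phenyl]-3-hydroxychroman-6-yl}chroman-3-one | c1ccccc1COc1ccc2c(c1)O[C@@H](c1ccc(OCc3ccccc3)c(OCc3ccccc3)c1)C(=O)[C@@H]2c1cc2c(cc1OCc1ccccc1)O[C@@H](c1ccc(OCc3ccccc3)c(OCc3ccccc3)c1)[C@@H](O)C2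
F4 | step 10 | (2S,3S)-2-(3,4-dihydroxyphenyl)chromane-3,7-diol (ent-epifisetinidol) | Oc1ccc2c(c1)O[C@@H](c1ccc(O)c(O)c1)[C@@H](O)C2
F5 | step 10 | (2S,3S,4R)-7-(benzyloxy)-2-[3,4-bis(benzyloxy)phenyl]-4-[(2S,3S)-2-(3,4-dihydroxyphenyl)-3,7-dihydroxychroman-6-yl]chroman-3-ol | c1ccccc1COc1ccc2c(c1)O[C@@H](c1ccc(OCc3ccccc3)c(OCc3ccccc3)c1)[C@@H](O)[C@@H]2c1cc2c(cc1O)O[C@@H](c1ccc(O)c(O)c1)[C@@H](O)C2
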